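**Retrosynthetic overview**

1. Locants: lactone carbonyl C1, C2 (methyl), C3 (OH), ring carbon C4, chain C5–C17, furan-3-yl on C17. The strategy rests on the C14 carbinol oxygen being 1,5-related to C10 of the (E)-C10=C11 alkene: O, C14, C13, C12, C11 and C10 can be held as a 3,4-dihydro-2H-pyran whose C10–O bond is later exchanged for the C9–C10 bond.
2. Last disconnection: the (Z)-C4=C5 alkene, by aldol addition of lithiated 4-methoxy-3-methylfuran-2(5H)-one to the C5 aldehyde, dehydration and O-demethylation.
3. Key disconnection: C9–C10 and C10–CH3, by 1,2-metallate rearrangement of the cuprate made from the 6-metallated dihydropyran (C10–C17) and the C5–C9 alkyllithium, then MeI; the ring oxygen leaves as the C14 alkoxide.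
4. The dihydropyran stannane comes from the δ-lactone (enol triflate, Me3SnSnMe3). C14 is set by lithiation–borylation of (R)-hex-5-en-2-yl 2,4,6-triisopropylbenzoate with the 3-(furan-3-yl)propyl boronic ester; C6 is set by Evans allylation.
5. Ring order: the furan is bought in 3-bromofuran; the temporary pyranone ring closes in step 8 and opens in step 16; the butenolide ring closes in step 19 and is attached in step 21.

Key step: step 16

Remark: in step 16 iodide 28 is used in about twofold amount, since only one alkyl ligand of the cuprate migrates; 42 and 43 are carried as mixtures of diastereomers at the two centres that step 22 converts into the C4=C5 alkene.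

**Route**

Step 1
Reactants: 1 (S)-propylene oxide
Product: 2 (S)-hex-5-en-2-ol
Conditions: CH2=CHCH2MgCl, CuI (10 mol%), THF, −40 to 0 °C; aq NH4Cl
Reagents that add atoms: allylmagnesium chloride, C=CC[Mg]Cl
Why: Copper-catalysed SN2 opening of the epoxide by the allyl Grignard reagent at the unsubstituted carbon should leave the stereocentre untouched (epoxide ring opening).

Step 2
Reactants: 2 (S)-hex-5-en-2-ol
Product: 3 (R)-hex-5-en-2-yl 2,4,6-triisopropylbenzoate
Conditions: 2,4,6-triisopropylbenzoic acid, PPh3, DIAD, THF, 0 °C to rt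
Reagents that add atoms: 2,4,6-triisopropylbenzoic acid, CC(C)c1cc(C(C)C)c(C(=O)O)c(C(C)C)c1
Why: Mitsunobu esterification displaces the alkoxyphosphonium by the carboxylate with inversion, which should give the (R)-benzoate needed for step 6.

Step 3
Reactants: 4 3-bromofuran
Product: 6 3-(furan-3-yl)propan-1-ol, via 3-furyllithium 5 (not isolated)
Conditions: n-BuLi, THF, −78 °C; oxetane, BF3·OEt2, −78 °C
Reagents that add atoms: oxetane, C1COC1
Why: Bromine–lithium exchange at −78 °C gives the 3-lithiofuran without isomerisation to the 2-lithio isomer, and BF3 activation lets it open oxetane (Lewis acid-promoted oxetane opening by an organolithium).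

Step 4
Reactants: 6 3-(furan-3-yl)propan-1-ol
Product: 7 3-(3-bromopropyl)furan
Conditions: CBr4, PPh3, CH2Cl2, 0 °C
Reagents that add atoms: carbon tetrabromide, BrC(Br)(Br)Br
Why: The Appel reaction converts the primary alcohol to the bromide under neutral conditions that the acid-sensitive furan tolerates.

Step 5
Reactants: 7 3-(3-bromopropyl)furan
Product: 8 2-[3-(furan-3-yl)propyl]-5,5-dimethyl-1,3,2-dioxaborinane
Conditions: bis(neopentyl glycolato)diboron (B2neop2), CuI (10 mol%), PPh3 (13 mol%), LiOMe, DMF, rt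
Reagents that add atoms: bis(neopentyl glycolato)diboron, CC1(C)COB(OC1)B1OCC(C)(C)CO1
Why: Copper-catalysed borylation of a primary alkyl bromide with a diboron reagent should deliver the unhindered neopentyl glycol boronic ester that hindered lithiated benzoates capture well.

Step 6
Reactants: 3 (R)-hex-5-en-2-yl 2,4,6-triisopropylbenzoate, 8 2-[3-(furan-3-yl)propyl]-5,5-dimethyl-1,3,2-dioxaborinane
Product: 12 (S)-8-(furan-3-yl)-5-methyloct-1-en-5-ol, via lithiated benzoate 9 (not isolated), via lithium boronate complex 10 (not isolated), via tertiary boronic ester 11 (not isolated)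
Conditions: 3 (1.3 equiv), s-BuLi (1.25 equiv), TMEDA, CPME, −60 °C; 8 (1.0 equiv), −60 °C then 50 °C; NaOH, H2O2, THF, 0 °C to rt
Reagents that add atoms: hydrogen peroxide, OO
Why: Lithiation–borylation: the hindered benzoate directs α-deprotonation with retention, 8 is captured with retention, the furylpropyl group then shifts from boron to carbon anti to the departing carboxylate (Matteson-type 1,2-metallate rearrangement, inversion at carbon), and oxidation of the C–B bond with retention should set C14 as (S) from the (R)-ester.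

Step 7
Reactants: 12 (S)-8-(furan-3-yl)-5-methyloct-1-en-5-ol
Product: 14 (S)-8-(furan-3-yl)-5-methyloctane-1,5-diol, via B-alkyl-9-BBN adduct 13 (not isolated)
Conditions: 9-BBN (2.5 equiv), THF, 0 °C to rt; NaOH, H2O2, 0 °C to rt
Reagents that add atoms: hydrogen peroxide, OO
Why: Anti-Markovnikov hydroboration of the terminal alkene with 9-BBN and oxidation of the C–B bond gives the primary alcohol at C10, the furan being much less reactive toward this borane.

Step 8
Reactants: 14 (S)-8-(furan-3-yl)-5-methyloctane-1,5-diol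
Product: 17 (S)-6-[3-(furan-3-yl)propyl]-6-methyltetrahydro-2H-pyran-2-one, via hydroxy aldehyde 15 (not isolated), via lactol 16 (not isolated)
Conditions: TEMPO (20 mol%), PhI(OAc)2, CH2Cl2, rt
Reagents that add atoms: none
Why: Oxoammonium-mediated oxidation takes only the primary alcohol to the aldehyde, the tertiary hydroxyl closes the six-membered lactol, and a second oxidation gives the δ-lactone (oxidative lactonisation of a 1,5-diol).

Step 9
Reactants: 17 (S)-6-[3-(furan-3-yl)propyl]-6-methyltetrahydro-2H-pyran-2-one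
Product: 19 (S)-2-[3-(furan-3-yl)propyl]-2-methyl-3,4-dihydro-2H-pyran-6-yl trifluoromethanesulfonate, via potassium enolate 18 (not isolated)
Conditions: KN(SiMe3)2, THF–DMPU, −78 °C; PhNTf2, −78 °C; rapid filtration through Et3N-deactivated silica, used at once
Reagents that add atoms: N-phenylbis(trifluoromethanesulfonimide), FC(F)(F)S(=O)(=O)N(c1ccccc1)S(=O)(=O)C(F)(F)F
Why: O-Sulfonylation of the potassium lactone enolate in a dipolar medium gives the ketene acetal triflate (enol triflate formation), the C14 centre being remote from the enolised position.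

Step 10
Reactants: 19 (S)-2-[3-(furan-3-yl)propyl]-2-methyl-3,4-dihydro-2H-pyran-6-yl trifluoromethanesulfonate
Product: 20 (S)-2-[3-(furan-3-yl)propyl]-2-methyl-6-(trimethylstannyl)-3,4-dihydro-2H-pyran
Conditions: Me3SnSnMe3, Pd(PPh3)4 (5 mol%), LiCl, THF, 65 °C; chromatography on basic alumina
Reagents that add atoms: hexamethylditin, C[Sn](C)(C)[Sn](C)(C)C
Why: Oxidative addition of the enol triflate to the zerovalent palladium catalyst, transmetallation with the ditin and reductive elimination give the α-alkoxyalkenyl stannane (palladium-catalysed stannylation of an enol triflate).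

Step 11
Reactants: 21 (R)-4-benzyl-3-propionyloxazolidin-2-one
Product: 23 (R)-4-benzyl-3-[(S)-2-methylpent-4-enoyl]oxazolidin-2-one, via sodium enolate 22 (not isolated)
Conditions: NaN(SiMe3)2, THF, −78 °C; allyl bromide, −78 to −40 °C
Reagents that add atoms: allyl bromide, C=CCBr
Why: Evans alkylation: the chelated (Z)-enolate is allylated on the face opposite the benzyl group of the (R)-auxiliary, which should set the future C6 as (S).

Step 12
Reactants: 23 (R)-4-benzyl-3-[(S)-2-methylpent-4-enoyl]oxazolidin-2-one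
Product: 24 (S)-2-methylpent-4-en-1-ol
Conditions: LiBH4, MeOH, Et2O, 0 °C
Reagents that add atoms: none
Why: Hydride reduction of the exocyclic imide carbonyl releases the primary alcohol and the auxiliary without epimerising the α-centre (reductive auxiliary cleavage).

Step 13
Reactants: 24 (S)-2-methylpent-4-en-1-ol
Product: 25 (S)-triisopropyl(2-methylpent-4-enyloxy)silane
Conditions: TIPSCl, imidazole, CH2Cl2, rt
Reagents that add atoms: chlorotriisopropylsilane, CC(C)[Si](Cl)(C(C)C)C(C)C
Why: Silylation of the primary alcohol gives a bulky ether that should withstand t-BuLi and the cuprate and resist silyl migration to carbon in step 16.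

Step 14
Reactants: 25 (S)-triisopropyl(2-methylpent-4-enyloxy)silane
Product: 27 (S)-4-methyl-5-(triisopropylsilyloxy)pentan-1-ol, via B-alkyl-9-BBN adduct 26 (not isolated)
Conditions: 9-BBN, THF, rt; NaOH, H2O2, 0 °C
Reagents that add atoms: hydrogen peroxide, OO
Why: Anti-Markovnikov hydroboration–oxidation of the terminal alkene gives the primary alcohol at the future C9.

Step 15
Reactants: 27 (S)-4-methyl-5-(triisopropylsilyloxy)pentan-1-ol
Product: 28 (S)-(5-iodo-2-methylpentyloxy)triisopropylsilane
Conditions: I2, PPh3, imidazole, CH2Cl2, 0 °C to rt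
Reagents that add atoms: iodine, II
Why: Appel-type iodination converts the primary alcohol to the iodide under buffered conditions that leave the silyl ether intact.

Step 16
Reactants: 20 (S)-2-[3-(furan-3-yl)propyl]-2-methyl-6-(trimethylstannyl)-3,4-dihydro-2H-pyran, 28 (S)-(5-iodo-2-methylpentyloxy)triisopropylsilane
Product: 34 (2S,6E,10S)-13-(furan-3-yl)-2,6,10-trimethyl-1-(triisopropylsilyloxy)tridec-6-en-10-ol, via alkyllithium 29 (not isolated), via lithium dialkylcuprate 30 (not isolated), via 6-lithiodihydropyran 31 (not isolated), via higher-order mixed cuprate 32 (not isolated), via rearranged alkenylcuprate 33 (not isolated)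
Conditions: 28 (2.1 equiv), t-BuLi (1.95 equiv per iodide), Et2O–pentane, −78 °C; CuBr·SMe2 (1.05 equiv), Et2O–Me2S, −78 to −40 °C; 20 (1.0 equiv) with MeLi (0.98 equiv), THF, −78 to −20 °C, added at −78 °C; then rt; MeI (excess), DMPU, 0 °C to rt; aq NH4Cl–NH3
Reagents that add atoms: iodomethane, CI
Why: MeLi exchanges tin for lithium at C10 without metallating the furan, and the 6-lithiodihydropyran 31 joins the dialkylcuprate 30 of monovalent copper to give the ate complex 32; on warming, one C5–C9 alkyl ligand shifts from copper to C10 in the plane of the enol ether, anti to the C10–O bond, so that the ring oxygen departs as the C14 lithium alkoxide with inversion at C10 and the C9–C10 bond is formed. The closest known reaction type is the 1,2-metallate rearrangement of α-alkoxyalkenyl cuprates derived from metallated dihydrofurans and dihydropyrans, followed by alkylation of the resulting alkenylcopper species; here only the leaving group differs, being a tertiary alkoxide. No ring is closed, since the temporary dihydropyran opens, and no stereocentre is created, C6 and C14 being carried through unchanged. The selectivity required is the E geometry of C10=C11: the ring holds oxygen cis to C12, inversion therefore places C9 trans to C12 and copper cis to it, and MeI alkylates the C10–Cu bond with retention so that the new methyl is cis to C12. Chemoselectivity rests on forming 29 with slightly less than two equivalents of t-BuLi and 31 with slightly less than one equivalent of MeLi, so that no free alkyllithium can metallate the furan or place a methyl ligand on copper before the rearrangement.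

Step 17
Reactants: 34 (2S,6E,10S)-13-(furan-3-yl)-2,6,10-trimethyl-1-(triisopropylsilyloxy)tridec-6-en-10-ol
Product: 35 (2S,6E,10S)-13-(furan-3-yl)-2,6,10-trimethyltridec-6-ene-1,10-diol
Conditions: Bu4NF, THF, rt
Reagents that add atoms: none
Why: Fluoride cleaves the Si–O bond of the primary silyl ether and leaves the alkene, furan and tertiary carbinol untouched (desilylation).

Step 18
Reactants: 35 (2S,6E,10S)-13-(furan-3-yl)-2,6,10-trimethyltridec-6-ene-1,10-diol
Product: 36 (2S,6E,10S)-13-(furan-3-yl)-10-hydroxy-2,6,10-trimethyltridec-6-enal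
Conditions: Dess–Martin periodinane, NaHCO3, CH2Cl2, 0 °C to rt; used at once
Reagents that add atoms: none
Why: Buffered Dess–Martin oxidation takes the primary alcohol to the aldehyde without epimerising the adjacent C6 centre, the tertiary alcohol being inert to oxidation.

Step 19
Reactants: 37 ethyl 2-methyl-3-oxobutanoate
Product: 39 4-hydroxy-3-methylfuran-2(5H)-one, via bromo ketoester 38 (not isolated)
Conditions: Br2, CHCl3, 0 °C to rt; then neat, 110 °C
Reagents that add atoms: none
Why: Bromination equilibrated by the HBr formed places bromine on the terminal methyl, and on heating the ester oxygen displaces bromide with loss of bromoethane to close the butenolide ring (5-exo-tet lactonisation, the classical tetronic acid synthesis).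

Step 20
Reactants: 39 4-hydroxy-3-methylfuran-2(5H)-one
Product: 40 4-methoxy-3-methylfuran-2(5H)-one
Conditions: Me2SO4, K2CO3, acetone, reflux
Reagents that add atoms: dimethyl sulfate, COS(=O)(=O)OC
Why: O-Alkylation of the vinylogous carboxylate with the hard methylating agent masks the acidic enol as its methyl ether.

Step 21
Reactants: 40 4-methoxy-3-methylfuran-2(5H)-one, 36 (2S,6E,10S)-13-(furan-3-yl)-10-hydroxy-2,6,10-trimethyltridec-6-enal
Product: 42 5-[(2S,6E,10S)-13-(furan-3-yl)-1,10-dihydroxy-2,6,10-trimethyltridec-6-en-1-yl]-4-methoxy-3-methylfuran-2(5H)-one (mixture of diastereomers at ring C5 and chain C1), via lithiated tetronate 41 (not isolated)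
Conditions: 40 (2.2 equiv), LiN(i-Pr)2, THF, −78 °C; 36, −78 °C; aq NH4Cl
Reagents that add atoms: none
Why: Deprotonation at the γ-carbon gives the 2-oxidofuran, which adds to the aldehyde at −78 °C faster than the aldehyde enolises (aldol addition of a lithiated tetronate); the two new centres are removed in step 22.

Step 22
Reactants: 42 5-[(2S,6E,10S)-13-(furan-3-yl)-1,10-dihydroxy-2,6,10-trimethyltridec-6-en-1-yl]-4-methoxy-3-methylfuran-2(5H)-one
Product: 44 (Z)-5-[(2S,6E,10S)-13-(furan-3-yl)-10-hydroxy-2,6,10-trimethyltridec-6-en-1-ylidene]-4-methoxy-3-methylfuran-2(5H)-one, via mesylate 43 (not isolated)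
Conditions: MsCl (1.2 equiv), Et3N, CH2Cl2, −20 °C; DBU, 0 °C to rt
Reagents that add atoms: none
Why: The secondary carbinol is mesylated far faster than the hindered tertiary one, and DBU-mediated E1cB elimination through the furanolate should give the Z-ylidene, in which the alkyl chain avoids the C3 methoxy group.

Step 23
Reactants: 44 (Z)-5-[(2S,6E,10S)-13-(furan-3-yl)-10-hydroxy-2,6,10-trimethyltridec-6-en-1-ylidene]-4-methoxy-3-methylfuran-2(5H)-one
Product: 45 (Z)-5-[(2S,6E,10S)-13-(furan-3-yl)-10-hydroxy-2,6,10-trimethyltridec-6-en-1-ylidene]-4-hydroxy-3-methylfuran-2(5H)-one (CNP0217216.2)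
Conditions: LiCl, DMF, 90 °C; dilute aq HCl, 0 °C
Reagents that add atoms: none
Why: Chloride attacks the O-methyl carbon of the vinylogous carbonate in an SN2 dealkylation and releases the lithium tetronate, which brief cold acidification converts to the tetronic acid without harming the furan or the tertiary alcohol.

**Compound list**

1 | (S)-propylene oxide | C[C@H]1CO1 | starting material
2 | (S)-hex-5-en-2-ol | C=CCC[C@H](C)O | intermediate
3 | (R)-hex-5-en-2-yl 2,4,6-triisopropylbenzoate | C=CCC[C@@H](C)OC(=O)c1c(C(C)C)cc(C(C)C)cc1C(C)C | intermediate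
4 | 3-bromofuran | Brc1ccoc1 | starting material
5 | 3-furyllithium | [Li]c1ccoc1 | intermediate
6 | 3-(furan-3-yl)propan-1-ol | OCCCc1ccoc1 | intermediate
7 | 3-(3-bromopropyl)furan | BrCCCc1ccoc1 | intermediate
8 | 2-[3-(furan-3-yl)propyl]-5,5-dimethyl-1,3,2-dioxaborinane | CC1(C)COB(CCCc2ccoc2)OC1 | intermediate
9 | (R)-2-lithiohex-5-en-2-yl 2,4,6-triisopropylbenzoate (lithium in place of the carbinol hydrogen) | C=CCC[C@@]([Li])(C)OC(=O)c1c(C(C)C)cc(C(C)C)cc1C(C)C | intermediate
10 | lithium boronate complex of 9 with 8 (boron in place of lithium) | [Li+].C=CCC[C@@](C)(OC(=O)c1c(C(C)C)cc(C(C)C)cc1C(C)C)[B-]1(CCCc2ccoc2)OCC(C)(C)CO1 | intermediate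
11 | 2-[(R)-8-(furan-3-yl)-5-methyloct-1-en-5-yl]-5,5-dimethyl-1,3,2-dioxaborinane | C=CCC[C@](B1OCC(C)(C)CO1)(C)CCCc2ccoc2 | intermediate
12 | (S)-8-(furan-3-yl)-5-methyloct-1-en-5-ol | C=CCC[C@](O)(C)CCCc1ccoc1 | intermediate
13 | (R)-1-(9-borabicyclo[3.3.1]nonan-9-yl)-8-(furan-3-yl)-5-methyloctan-5-ol (same spatial arrangement at C5 as 12; the descriptor changes by priority only) | C[C@@](O)(CCCCB1C2CCCC1CCC2)CCCc1ccoc1 | intermediate
14 | (S)-8-(furan-3-yl)-5-methyloctane-1,5-diol | OCCCC[C@@](C)(O)CCCc1ccoc1 | intermediate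
15 | (S)-8-(furan-3-yl)-5-hydroxy-5-methyloctanal | O=CCCC[C@@](C)(O)CCCc1ccoc1 | intermediate
16 | (6S)-6-[3-(furan-3-yl)propyl]-6-methyltetrahydro-2H-pyran-2-ol (anomer mixture) | OC1CCC[C@@](C)(O1)CCCc2ccoc2 | intermediate
17 | (S)-6-[3-(furan-3-yl)propyl]-6-methyltetrahydro-2H-pyran-2-one | O=C1CCC[C@@](C)(O1)CCCc2ccoc2 | intermediate
18 | potassium (S)-2-[3-(furan-3-yl)propyl]-2-methyl-3,4-dihydro-2H-pyran-6-olate | [K+].[O-]C1=CCC[C@@](C)(O1)CCCc2ccoc2 | intermediate
19 | (S)-2-[3-(furan-3-yl)propyl]-2-methyl-3,4-dihydro-2H-pyran-6-yl trifluoromethanesulfonate | FC(F)(F)S(=O)(=O)OC1=CCC[C@@](C)(O1)CCCc2ccoc2 | intermediate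
20 | (S)-2-[3-(furan-3-yl)propyl]-2-methyl-6-(trimethylstannyl)-3,4-dihydro-2H-pyran | C[Sn](C)(C)C1=CCC[C@@](C)(O1)CCCc2ccoc2 | intermediate
21 | (R)-4-benzyl-3-propionyloxazolidin-2-one | CCC(=O)N1[C@H](Cc2ccccc2)COC1=O | starting material
22 | sodium (Z)-enolate of 21 | [Na+].C/C=C(\[O-])N1[C@H](Cc2ccccc2)COC1=O | intermediate
23 | (R)-4-benzyl-3-[(S)-2-methylpent-4-enoyl]oxazolidin-2-one | C=CC[C@H](C)C(=O)N1[C@H](Cc2ccccc2)COC1=O | intermediate
24 | (S)-2-methylpent-4-en-1-ol | C=CC[C@H](C)CO | intermediate
25 | (S)-triisopropyl(2-methylpent-4-enyloxy)silane | C=CC[C@H](C)CO[Si](C(C)C)(C(C)C)C(C)C | intermediate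
26 | (S)-{[5-(9-borabicyclo[3.3.1]nonan-9-yl)-2-methylpentyl]oxy}triisopropylsilane | CC(C)[Si](C(C)C)(C(C)C)OC[C@@H](C)CCCB1C2CCCC1CCC2 | intermediate
27 | (S)-4-methyl-5-(triisopropylsilyloxy)pentan-1-ol | CC(C)[Si](C(C)C)(C(C)C)OC[C@@H](C)CCCO | intermediate
28 | (S)-(5-iodo-2-methylpentyloxy)triisopropylsilane | CC(C)[Si](C(C)C)(C(C)C)OC[C@@H](C)CCCI | intermediate
29 | (S)-[4-methyl-5-(triisopropylsilyloxy)pentyl]lithium | CC(C)[Si](C(C)C)(C(C)C)OC[C@@H](C)CCC[Li] | intermediate
30 | lithium bis[(S)-4-methyl-5-(triisopropylsilyloxy)pentyl]cuprate | [Li+].CC(C)[Si](C(C)C)(C(C)C)OC[C@@H](C)CCC[Cu-]CCC[C@H](C)CO[Si](C(C)C)(C(C)C)C(C)C | intermediate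
31 | (S)-{6-[3-(furan-3-yl)propyl]-6-methyl-5,6-dihydro-4H-pyran-2-yl}lithium | [Li]C1=CCC[C@@](C)(O1)CCCc2ccoc2 | intermediate
32 | dilithium dialkyl(dihydropyranyl)cuprate from 30 and 31 | [Li+].[Li+].CC(C)[Si](C(C)C)(C(C)C)OC[C@@H](C)CCC[Cu-2](CCC[C@H](C)CO[Si](C(C)C)(C(C)C)C(C)C)C1=CCC[C@@](C)(O1)CCCc2ccoc2 | intermediate
33 | dilithium alkyl(alkenyl)cuprate alkoxide after the 1,2-shift (copper on C10, cis to C12) | [Li+].[Li+].CC(C)[Si](C(C)C)(C(C)C)OC[C@@H](C)CCC/C([Cu-]CCC[C@H](C)CO[Si](C(C)C)(C(C)C)C(C)C)=C/CC[C@@](C)([O-])CCCc1ccoc1 | intermediate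
34 | (2S,6E,10S)-13-(furan-3-yl)-2,6,10-trimethyl-1-(triisopropylsilyloxy)tridec-6-en-10-ol | CC(C)[Si](C(C)C)(C(C)C)OC[C@@H](C)CCC/C(C)=C/CC[C@@](C)(O)CCCc1ccoc1 | intermediate
35 | (2S,6E,10S)-13-(furan-3-yl)-2,6,10-trimethyltridec-6-ene-1,10-diol | OC[C@@H](C)CCC/C(C)=C/CC[C@@](C)(O)CCCc1ccoc1 | intermediate
36 | (2S,6E,10S)-13-(furan-3-yl)-10-hydroxy-2,6,10-trimethyltridec-6-enal | O=C[C@@H](C)CCC/C(C)=C/CC[C@@](C)(O)CCCc1ccoc1 | intermediate
37 | ethyl 2-methyl-3-oxobutanoate | CCOC(=O)C(C)C(C)=O | starting material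
38 | ethyl 4-bromo-2-methyl-3-oxobutanoate | CCOC(=O)C(C)C(=O)CBr | intermediate
39 | 4-hydroxy-3-methylfuran-2(5H)-one | CC1=C(O)COC1=O | intermediate
40 | 4-methoxy-3-methylfuran-2(5H)-one | CC1=C(OC)COC1=O | intermediate
41 | lithium 4-methoxy-3-methylfuran-2-olate | [Li+].COC1=COC([O-])=C1C | intermediate
42 | 5-[(2S,6E,10S)-13-(furan-3-yl)-1,10-dihydroxy-2,6,10-trimethyltridec-6-en-1-yl]-4-methoxy-3-methylfuran-2(5H)-one (diastereomer mixture at ring C5 and chain C1) | CC1=C(OC)C(C(O)[C@@H](C)CCC/C(C)=C/CC[C@@](C)(O)CCCc2ccoc2)OC1=O | intermediate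
43 | (2S,6E,10S)-13-(furan-3-yl)-10-hydroxy-1-(3-methoxy-4-methyl-5-oxo-2,5-dihydrofuran-2-yl)-2,6,10-trimethyltridec-6-en-1-yl methanesulfonate (diastereomer mixture) | CC1=C(OC)C(C(OS(C)(=O)=O)[C@@H](C)CCC/C(C)=C/CC[C@@](C)(O)CCCc2ccoc2)OC1=O | intermediate
44 | (Z)-5-[(2S,6E,10S)-13-(furan-3-yl)-10-hydroxy-2,6,10-trimethyltridec-6-en-1-ylidene]-4-methoxy-3-methylfuran-2(5H)-one | CC1=C(OC)/C(=C/[C@@H](C)CCC/C(C)=C/CC[C@@](C)(O)CCCc2ccoc2)OC1=O | intermediate
45 | (Z)-5-[(2S,6E,10S)-13-(furan-3-yl)-10-hydroxy-2,6,10-trimethyltridec-6-en-1-ylidene]-4-hydroxy-3-methylfuran-2(5H)-one | CC1=C(O)/C(=C/[C@@H](C)CCC/C(C)=C/CC[C@@](C)(O)CCCc2ccoc2)OC1=O | target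

**Step count and risks**

Total step count: 23. Longest linear sequence: 14 steps (steps 3–10, 16–18 and 21–23).

Steps most likely to fail:

Step 16. The alkyl shift from copper to C10 may be slow or incomplete for the six-membered ring with a hindered tertiary alkoxide as leaving group, so that the metallated dihydropyran is merely protonated on work-up; methylation of the alkenylcopper may also stay incomplete. The fallback sets out from 20 and 28 and comes back at 34. Tin–lithium exchange of 20 as before is followed by alkylation of 31 with iodide 28 in THF–DMPU to give (S)-2-[3-(furan-3-yl)propyl]-2-methyl-6-[(S)-4-methyl-5-(triisopropylsilyloxy)pentyl]-3,4-dihydro-2H-pyran F1. Nickel-catalysed coupling of F1 with MeMgBr (NiCl2(PPh3)2, reduced in the flask to zerovalent nickel, toluene, reflux) then replaces the ring oxygen at C10 by methyl with retention and opens the ring to 34. This ring-opening coupling is established for 6-alkyl-3,4-dihydro-2H-pyrans and gives the same E geometry, because the methyl takes the place of the oxygen cis to C12.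

Step 6. Capture of the hindered lithiated benzoate by the boronic ester may be incomplete, the carbanion may lose configuration before capture, and unconsumed s-BuLi may metallate the furan. The fallback sets out from 7 and comes back at 12. Finkelstein exchange (NaI, acetone) gives 3-(3-iodopropyl)furan F2. The acetal of (R)-lactic acid and pivalaldehyde, (2R,5R)-2-tert-butyl-5-methyl-1,3-dioxolan-4-one F3 (acid-catalysed condensation, cis isomer crystallised), is deprotonated with LiN(i-Pr)2 at −78 °C and alkylated with F2 anti to the tert-butyl group to give (2R,5S)-2-tert-butyl-5-[3-(furan-3-yl)propyl]-5-methyl-1,3-dioxolan-4-one F4 (self-regeneration of the stereocentre). LiAlH4 reduction gives (S)-5-(furan-3-yl)-2-methylpentane-1,2-diol F5, and TsCl in pyridine gives the primary tosylate (S)-5-(furan-3-yl)-2-hydroxy-2-methylpentyl 4-methylbenzenesulfonate F6. K2CO3 in MeOH closes (S)-2-[3-(furan-3-yl)propyl]-2-methyloxirane F7, and CH2=CHCH2MgCl with CuI opens it at the CH2 terminus to give 12.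

Step 9. The ketene acetal triflate may hydrolyse or decompose before stannylation, and the enolate may be sulfonylated on carbon. The fallback sets out from 17 and comes back at 31, inside step 16. Reduction with i-Bu2AlH at −78 °C gives lactol 16, which benzenesulfinic acid and CaCl2 in CH2Cl2 convert to (6S)-6-[3-(furan-3-yl)propyl]-6-methyl-2-(phenylsulfonyl)tetrahydro-2H-pyran F8. Deprotonation α to sulfur with n-BuLi at −78 °C and capture with Bu3SnCl give (6S)-tributyl{6-[3-(furan-3-yl)propyl]-6-methyl-2-(phenylsulfonyl)tetrahydro-2H-pyran-2-yl}stannane F9. On warming with i-Pr2NEt this loses benzenesulfinic acid to give (S)-tributyl{6-[3-(furan-3-yl)propyl]-6-methyl-5,6-dihydro-4H-pyran-2-yl}stannane F10. Tin–lithium exchange of F10 with n-BuLi gives 31, which enters the cuprate sequence of step 16 unchanged.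

**Further compounds**

F1 | step 16 | (S)-2-[3-(furan-3-yl)propyl]-2-methyl-6-[(S)-4-methyl-5-(triisopropylsilyloxy)pentyl]-3,4-dihydro-2H-pyran | CC(C)[Si](C(C)C)(C(C)C)OC[C@@H](C)CCCC1=CCC[C@@](C)(O1)CCCc2ccoc2
F2 | step 6 | 3-(3-iodopropyl)furan | ICCCc1ccoc1
F3 | step 6 | (2R,5R)-2-tert-butyl-5-methyl-1,3-dioxolan-4-one | C[C@H]1O[C@@H](C(C)(C)C)OC1=O
F4 | step 6 | (2R,5S)-2-tert-butyl-5-[3-(furan-3-yl)propyl]-5-methyl-1,3-dioxolan-4-one | C[C@@]1(CCCc2ccoc2)O[C@@H](C(C)(C)C)OC1=O
F5 | step 6 | (S)-5-(furan-3-yl)-2-methylpentane-1,2-diol | C[C@@](CCCc1ccoc1)(O)CO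
F6 | step 6 | (S)-5-(furan-3-yl)-2-hydroxy-2-methylpentyl 4-methylbenzenesulfonate | C[C@@](CCCc1ccoc1)(O)COS(=O)(=O)c1ccc(C)cc1
F7 | step 6 | (S)-2-[3-(furan-3-yl)propyl]-2-methyloxirane | C[C@@]1(CCCc2ccoc2)OC1
F8 | step 9 | (6S)-6-[3-(furan-3-yl)propyl]-6-methyl-2-(phenylsulfonyl)tetrahydro-2H-pyran | O=S(=O)(c1ccccc1)C1CCC[C@@](C)(O1)CCCc2ccoc2
F9 | step 9 | (6S)-tributyl{6-[3-(furan-3-yl)propyl]-6-methyl-2-(phenylsulfonyl)tetrahydro-2H-pyran-2-yl}stannane | CCCC[Sn](CCCC)(CCCC)C1(S(=O)(=O)c2ccccc2)CCC[C@@](C)(O1)CCCc3ccoc3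
F10 | step 9 | (S)-tributyl{6-[3-(furan-3-yl)propyl]-6-methyl-5,6-dihydro-4H-pyran-2-yl}stannane | CCCC[Sn](CCCC)(CCCC)C1=CCC[C@@](C)(O1)CCCc2ccoc2
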